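## The problem

Target 26 is a eudesmane: a trans-fused decalin whose ring A carries all four stereocentres (C3, C4, C5 and C10, contiguous) and whose ring B carries a cross-conjugated 7(11)-en-8-one. In eudesmane numbering it is the 3β-angelate, 4α-acetate, 5α-H, 10β-methyl compound, (3S,4S,5R,10R).

The quaternary C10 cannot be corrected once made, so it has to come from an enantioselective step. The other three centres can be derived from it:
- C4: the axial C10 methyl group shields the β-face of ring A, so oxygen can be delivered to C4 from the α-face.
- C5: it is epimerisable for as long as C4 is a ketone, and the trans fusion is the thermodynamic one.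
- C3: a C3 ketone should accept hydride axially and give the equatorial 3β-alcohol.

The C3 and C4 oxygens are trans and both equatorial. Neither syn-dihydroxylation nor diaxial epoxide opening of a 3-ene gives this arrangement directly, so one centre must be inverted.

Three groups will not survive rough treatment:
- The angelate: its Z alkene isomerises to the tiglate under acid, base or nucleophilic catalysis.
- The tertiary acetate: it is hard to introduce and can migrate to a free neighbouring hydroxyl.
- The α-isopropylidene ketone: it can deconjugate or be reduced.

The enabling feature lies in ring B. The C8 oxygen sits next to C7, which bears the three-carbon unit C11–C13. A C8 hydroxyl beside a C7 isopropenyl group is what an aldehyde at C8 and a prenyl group on C5 (C6–C7=C11) leave behind after an intramolecular carbonyl-ene reaction. Ring B can therefore be closed through the C7–C8 bond with every ring-B carbon and the oxygen already in place.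

## Retrosynthesis

**Acyl C–O bonds.** The angelate is cut first (26 ⇒ 23 + 24), so that the isomerisation-prone ester meets no further reagent. The acetate is cut one stage earlier, at ketol 21 (22 ⇒ 21): there the tertiary hydroxyl is the only one in the molecule, so selectivity and acyl migration do not arise. Between the two lies the C3–H bond (23 ⇒ 22). The forward reduction must choose the saturated α-acetoxy ketone over the conjugated C8 ketone and must deliver hydride from the α-face.

**C3–O and C4–O bonds.** Both oxygens are traced to the 3-ene of dienone 19 through syn-dihydroxylation (20 ⇒ 19) and oxidation of the secondary carbinol (21 ⇒ 20). The neighbouring options are worse. Methyl addition to a C4 ketone would come from the α-face and give the 4β-alcohol. Epoxide opening would give a diaxial diol. Dihydroxylation from the α-face sets C4 correctly and leaves only C3 to be inverted by the oxidation–reduction pair. The forward step must spare the 7(11)-alkene, which is tetrasubstituted and electron-poor in 19; this is why the enone is formed before the diol.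

**C4–C15 bond and the ring-B enone.** Dienone 19 is simplified in two ways. The enone goes back to homoallylic alcohol 17 (oxidation, then alkene migration into conjugation). The C4 methyl group goes back through silyl ether 16 to enol triflate 15 and ketone 13 (16 ⇒ 15 ⇒ 13 ⇒ 12). A cross-coupling on a kinetically formed enol triflate fixes the alkene at C3–C4. The alternative, methylenation of the ketone and isomerisation, would not control the alkene position. The ring-B alcohol is silylated during this phase because a free hydroxyl or a C8 ketone would interfere with regioselective enolisation at C3.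

**C7–C8 bond (key disconnection).** Hydroxy ketone 12 is opened to keto aldehyde 11. This removes ring B and two stereocentres and leaves a monocyclic ketone with a single fixed stereocentre. The competing cuts of ring B (C5–C6 or C9–C10) would need a new functional handle; the C7–C8 cut uses only the aldehyde and the prenyl alkene, and the ene reaction returns exactly the C8 oxygen and the C7 three-carbon unit that the target requires. The forward reaction must engage the aldehyde and not the ring ketone, and must transfer hydrogen instead of capturing chloride.

**C8 oxidation level.** Aldehyde 11 comes from alcohol 10, and 10 from the vinyl group of ketone 8 by terminal hydroboration–oxidation. A vinyl group is the simplest two-carbon unit that can be placed on a quaternary carbon by conjugate addition, and it can be told apart from the prenyl alkene by its substitution.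

**C5–C6 and C9–C10 bonds.** Ketone 8 is cut at the prenyl group to enol ether 5 and prenyl bromide 6. Enol ether 5 is cut at the vinyl group to enone 1 and vinylmagnesium bromide 2. Conjugate addition creates the quaternary centre enantioselectively and hands over the enolate on the correct side, so the alkylation is regiospecific. The alkylation is not asked to control C5: that centre remains α to a ketone until ring B is closed, and is then set thermodynamically.

## Roads not taken

Alternative 1: Transannular cyclisation. The cut is the C5–C10 bond, which opens both rings to a ten-membered (E,E)-dienone, the 3-silyloxygermacrone A1. In the forward step, dilute aqueous acid would protonate C1 of the 1(10)-alkene, C5 would bond to C10 across the ring, and water would quench the C4 cation, giving the 3β-silyloxy-4α-hydroxy enone A2.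
- Merits: one step closes both rings, sets C5 and C10 and installs the C4 oxygen, with the isopropylidene ketone present from the start. From A2 only acetylation, desilylation and angeloylation remain. This endgame is clearly shorter than the six steps needed after 19.
- Weak points: A1 needs an enantiopure, C3-oxygenated cyclodecadienone with two E trisubstituted alkenes, which is a medium-ring problem of its own. The cyclisation has several outcomes that are hard to steer: which alkene is protonated, elimination against water capture, and the face of capture at C4. The absolute configuration of C5 and C10 would rest on relay from the single C3 centre through a flexible ring. Such dienes also undergo Cope rearrangement on warming.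
- Comparison: in step count and in direct C4 oxygenation this road is better. The chosen plan sets against it that each stereocentre is made by a separate operation with close precedent and that no medium ring has to be built.

Alternative 2: Dearomative para-allylation. The cut is the C9–C10 bond, back to phenol A3, a 2,4-dimethylphenol whose C3 side chain ends in a 2-substituted allyl carbonate. In the forward step, Pd2(dba)3 (zerovalent palladium) with a chiral diphosphine would ionise the carbonate and the phenolate would attack the π-allyl unit through its para carbon, closing ring B and creating C10 in dienone A4.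
- Merits: the precursor is assembled by ordinary arene chemistry, and the catalyst sets C10 in the ring-forming step. Ring A of A4 is better suited to the C4/C5 problem than anything in the chosen route. Dissolving-metal reduction of the 4-en-3-one would set the trans fusion unambiguously and release the C3–C4 enolate for α-face oxidation. That gives the 4α-hydroxy 3-ketone without the dihydroxylation–oxidation detour.
- Weak points: the tether-bearing carbon has two methyl-substituted neighbours, the para carbon (C10) and the ortho carbon (C4). Attack at either closes a six-membered ring, so regiochemistry rests on the catalyst alone. Ring B of A4 carries only an exocyclic methylene at C8 and nothing at C7. The ketone would need alkene cleavage in the presence of a dienone, and the three-carbon unit would need an aldol-type introduction at C7 rather than C9. The 1,2-alkene must also be reduced selectively.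
- Comparison: this road is as good or better for C10 and for ring A. The chosen plan sets against it that the ene closure delivers ring B complete, with the C8 oxygen and the C7 unit in place, and has no ortho/para question.

Alternative 3: Gold-catalysed enyne bicyclisation. The cuts are the C4–C5 and C9–C10 bonds, back to the acyclic C15 chain A5: a methyl alkyne, an (E)-trisubstituted alkene and a silyl dienol ether. In the forward step, the appropriate enantiomer of DTBM-SEGPHOS(AuCl)2 activated by AgSbF6 (monovalent gold) would activate the alkyne. C5 would attack C4, and C9 of the dienol ether would trap the C10 cation, giving dienone A6.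
- Merits: both rings and both ring-fusion centres arise in one step, with the E alkene translating into the trans fusion. A6 is the same compound as 19, which the chosen route reaches only after ten steps. With a short assembly of A5 this road would be markedly more step-economical, and the endgame would be shared.
- Weak points: enantiocontrol of a cationic cascade by a ligand on linearly coordinated gold depends strongly on the substrate. The terminator is a cross-conjugated silyl dienol ether on a tetrasubstituted alkene. It is the most nucleophilic and most acid-labile part of A5 and may react out of sequence or lose silicon. Closure at the alkyne must be endo to give the six-membered ring A. A5 needs a stereodefined trisubstituted alkene.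
- Comparison: this road is better in step economy. The chosen plan sets against it reliability: C10 comes from an established conjugate-addition manifold, ring B from an ene closure with the citronellal precedent, and no single step must control two stereocentres and two ring closures at once.

Key step: step 5

Assumption: the enolate prenylation of step 2 is not expected to be diastereoselective, so 8, 10 and 11 are drawn as their 2,3-trans epimers but are carried forward with their C2 epimers; that carbon (C5 of the eudesmane) stays α to a ketone until step 5, whose base treatment is relied on to set the trans ring fusion.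

## Route

Step 1
Reactants: 1 3-methylcyclohex-2-en-1-one; 2 vinylmagnesium bromide
Product: 5 (R)-trimethyl[(3-methyl-3-vinylcyclohex-1-en-1-yl)oxy]silane, via dimethyl(vinyl)aluminium 3 (not isolated), via dimethylaluminium enolate 4 (not isolated)
Conditions: 2, Me2AlCl, Et2O, 0 °C; then 1, copper thiophene-2-carboxylate Cu(O2CC4H3S) (5 mol %), chiral phosphinamine ligand Ph2P–N[CH(CH3)(2-naphthyl)]2 (10 mol %), Et2O, −30 °C; then TMSOTf, −30 → 0 °C; Et3N, aq. NaHCO3 work-up
Reagents that add atoms: trimethylsilyl trifluoromethanesulfonate, C[Si](C)(C)OS(=O)(=O)C(F)(F)F; chlorodimethylalane, C[Al](C)Cl (aluminium and methyl groups of 3 and 4 only)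
Why: Copper-catalysed asymmetric conjugate addition of an alkenylalane to a β-substituted cyclohexenone, in which the sp2 group transfers in preference to methyl; the ligand antipode is chosen to give the R enol ether (the (S)-3-methyl-3-vinylcyclohexanone series), which sets the quaternary carbon that becomes C10. O-Silylation of aluminium enolate 4 fixes the enolate on the side of the quaternary carbon, which later deprotonation of the free ketone could not do.

Step 2
Reactants: 5 (R)-trimethyl[(3-methyl-3-vinylcyclohex-1-en-1-yl)oxy]silane; 6 prenyl bromide (1-bromo-3-methylbut-2-ene)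
Product: 8 (2R,3R)-3-methyl-2-(3-methylbut-2-en-1-yl)-3-vinylcyclohexan-1-one, via lithium enolate 7 (not isolated)
Conditions: MeLi, THF, 0 → 23 °C; then DMPU, 6, −78 → −20 °C
Reagents that add atoms: methyllithium, [Li]C (lithium of 7 only)
Why: Methyllithium cleaves the O–Si bond and releases lithium enolate 7 with its regiochemistry intact, and SN2 alkylation by the reactive allylic bromide forms the C5–C6 bond before proton transfer can scramble the enolate. The new centre is not expected to form selectively because the neighbouring quaternary carbon offers methyl and vinyl groups of similar size; it is α to the ketone and is settled in step 5.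

Step 3
Reactants: 8 (2R,3R)-3-methyl-2-(3-methylbut-2-en-1-yl)-3-vinylcyclohexan-1-one
Product: 10 (2R,3R)-3-(2-hydroxyethyl)-3-methyl-2-(3-methylbut-2-en-1-yl)cyclohexan-1-one, via pinacol boronate 9 (not isolated)
Conditions: pinacolborane, RhCl(PPh3)3 (2 mol %), CH2Cl2, 23 °C; then NaBO3·4H2O, THF/H2O, 23 °C
Reagents that add atoms: pinacolborane, [H]B1OC(C)(C)C(C)(C)O1 (boronate group of 9 only); sodium perborate, [Na+].[O-]B1OO1 (hydroxyl oxygen)
Why: Rhodium-catalysed hydroboration places boron on the terminal carbon of the monosubstituted vinyl group only; the trisubstituted prenyl alkene is inert to this catalyst and the hindered ketone should not be reduced at a competitive rate, the known chemoselectivity of the catalysed reaction of keto alkenes. Perborate oxidises the C–B bond to the primary alcohol under near-neutral conditions; no stereocentre is formed.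

Step 4
Reactants: 10 (2R,3R)-3-(2-hydroxyethyl)-3-methyl-2-(3-methylbut-2-en-1-yl)cyclohexan-1-one
Product: 11 (2R,3R)-3-methyl-2-(3-methylbut-2-en-1-yl)-3-(2-oxoethyl)cyclohexan-1-one
Conditions: Dess–Martin periodinane, NaHCO3, CH2Cl2, 0 → 23 °C
Reagents that add atoms: none
Why: Dess–Martin oxidation stops at the aldehyde, and the buffered, non-basic medium avoids aldol reaction of the keto aldehyde; the aldehyde α-carbon is a CH2 next to a quaternary centre, so nothing epimerisable is created.

Step 5
Reactants: 11 (2R,3R)-3-methyl-2-(3-methylbut-2-en-1-yl)-3-(2-oxoethyl)cyclohexan-1-one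
Product: 12 (4aR,6S,7R,8aR)-6-hydroxy-4a-methyl-7-(prop-1-en-2-yl)octahydronaphthalen-1(2H)-one
Conditions: Me2AlCl (1.5 equiv), CH2Cl2, −78 → −20 °C; aq. HCl work-up; then K2CO3, MeOH, 23 °C
Reagents that add atoms: none
Why: Me2AlCl binds the aldehyde oxygen; C7 of the trisubstituted prenyl alkene attacks C8 while a hydrogen of an allylic methyl group passes to oxygen through a chair-like six-membered array, and loss of methane from the methylaluminium alkoxide makes the step irreversible. The closest known reaction is the Lewis-acid type 1 intramolecular carbonyl-ene cyclisation of citronellal to isopulegol, which has the same tether and the same alkene. Ring B closes as a six-membered ring, exo with respect to the alkene (C7 becomes a ring atom, C11 stays outside). At C8 the complexed carbonyl lies equatorial, away from the axial C10 methyl group, which gives the 8α-alcohol; at C7 the alkene arm is equatorial in the chair, which places the isopropenyl group β and trans to the hydroxyl; neither centre matters later, since both are removed in step 10. C5 ends trans to the C10 methyl group because K2CO3 in methanol equilibrates this α-keto methine, so that cis-fused ketol from the C2 epimer of 11 is drawn into the all-equatorial trans-decalone 12. The step needs aldehyde-over-ketone selectivity, secured by the higher reactivity of the aldehyde complex and by geometry (the ketone could only form a four-membered ring with the alkene). It also needs hydrogen transfer to outrun chloride capture and aldol closure, which the limited amount of Me2AlCl, the proton-scavenging Al–Me bond and the low temperature favour.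

Step 6
Reactants: 12 (4aR,6S,7R,8aR)-6-hydroxy-4a-methyl-7-(prop-1-en-2-yl)octahydronaphthalen-1(2H)-one
Product: 13 (4aR,6S,7R,8aR)-6-[(tert-butyldimethylsilyl)oxy]-4a-methyl-7-(prop-1-en-2-yl)octahydronaphthalen-1(2H)-one
Conditions: TBSCl, imidazole, DMF, 40 °C
Reagents that add atoms: tert-butyldimethylsilyl chloride, CC(C)(C)[Si](C)(C)Cl
Why: Standard silylation of the equatorial secondary alcohol; the ether masks C8 during the enolate and Grignard chemistry at C4 and is stable to both.

Step 7
Reactants: 13 (4aR,6S,7R,8aR)-6-[(tert-butyldimethylsilyl)oxy]-4a-methyl-7-(prop-1-en-2-yl)octahydronaphthalen-1(2H)-one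
Product: 15 (4aR,6S,7R,8aR)-6-[(tert-butyldimethylsilyl)oxy]-4a-methyl-7-(prop-1-en-2-yl)-3,4,4a,5,6,7,8,8a-octahydronaphthalen-1-yl trifluoromethanesulfonate, via potassium enolate 14 (not isolated)
Conditions: KN(SiMe3)2, THF, −78 °C; then PhNTf2, −78 → 0 °C
Reagents that add atoms: N-phenylbis(trifluoromethanesulfonimide), O=S(=O)(N(c1ccccc1)S(=O)(=O)C(F)(F)F)C(F)(F)F; potassium bis(trimethylsilyl)amide, [K+].C[Si](C)(C)[N-][Si](C)(C)C (potassium of 14 only)
Why: Kinetic deprotonation by the bulky amide removes a C3 methylene hydrogen instead of the hindered ring-fusion hydrogen at C5, and O-sulfonylation of enolate 14 gives the C3=C4 enol triflate regiospecifically. C5 is untouched under these non-equilibrating conditions and is no longer epimerisable afterwards.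

Step 8
Reactants: 15 (4aR,6S,7R,8aR)-6-[(tert-butyldimethylsilyl)oxy]-4a-methyl-7-(prop-1-en-2-yl)-3,4,4a,5,6,7,8,8a-octahydronaphthalen-1-yl trifluoromethanesulfonate
Product: 16 tert-butyldimethylsilyl ether of (5R,7R,8S,10R)-eudesma-3,11-dien-8-ol (8α-silyloxy)
Conditions: MeMgBr, Fe(acac)3 (5 mol %), THF/NMP, −30 → 0 °C
Reagents that add atoms: methylmagnesium bromide, C[Mg]Br
Why: Iron-catalysed Kumada-type cross-coupling of an alkenyl triflate with an alkyl Grignard reagent replaces the triflate by methyl without moving the alkene, which installs C15 and the 3-ene; the silyl ether and the isopropenyl group are inert.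

Step 9
Reactants: 16 tert-butyldimethylsilyl ether of (5R,7R,8S,10R)-eudesma-3,11-dien-8-ol
Product: 17 (5R,7R,8S,10R)-eudesma-3,11-dien-8-ol
Conditions: Bu4NF, THF, 23 °C
Reagents that add atoms: none
Why: Fluoride cleaves the Si–O bond and frees the C8 alcohol for oxidation; nothing else in 16 reacts with fluoride.

Step 10
Reactants: 17 (5R,7R,8S,10R)-eudesma-3,11-dien-8-ol
Product: 19 (5R,10R)-eudesma-3,7(11)-dien-8-one, via eudesma-3,11-dien-8-one 18 (not isolated)
Conditions: Dess–Martin periodinane, NaHCO3, CH2Cl2, 0 → 23 °C; filtration; then DBU, CH2Cl2, 23 °C
Reagents that add atoms: none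
Why: Oxidation gives β,γ-unsaturated ketone 18, whose C7 hydrogen is both α to the carbonyl and allylic; DBU removes it and reprotonation at the terminal carbon moves the alkene into conjugation (the isopulegone-to-pulegone isomerisation), the tetrasubstituted enone being the thermodynamic isomer. Both stereocentres made in step 5 disappear here.

Step 11
Reactants: 19 (5R,10R)-eudesma-3,7(11)-dien-8-one
Product: 20 (3R,4S,5R,10R)-3,4-dihydroxyeudesm-7(11)-en-8-one (3α,4α-diol)
Conditions: OsO4 (2 mol %), N-methylmorpholine N-oxide, acetone/H2O, 23 °C
Reagents that add atoms: N-methylmorpholine N-oxide, C[N+]1([O-])CCOCC1; water, O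
Why: Upjohn dihydroxylation: OsO4 adds suprafacially to the electron-rich trisubstituted 3-ene from the α-face, opposite the C10 methyl group that is syn-axial to C4; this sets C4 (4α-hydroxyl, 4β-methyl) and gives the 3α-alcohol. The tetrasubstituted, electron-poor enone alkene is expected to be inert.

Step 12
Reactants: 20 (3R,4S,5R,10R)-3,4-dihydroxyeudesm-7(11)-en-8-one
Product: 21 (4S,5R,10R)-4-hydroxyeudesm-7(11)-ene-3,8-dione
Conditions: Dess–Martin periodinane, NaHCO3, CH2Cl2, 0 °C
Reagents that add atoms: none
Why: Only the secondary C3 carbinol can be oxidised, and this reagent converts secondary–tertiary 1,2-diols into α-ketols without C–C cleavage; the C3 centre that had the wrong configuration is erased.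

Step 13
Reactants: 21 (4S,5R,10R)-4-hydroxyeudesm-7(11)-ene-3,8-dione
Product: 22 (4S,5R,10R)-4-acetoxyeudesm-7(11)-ene-3,8-dione
Conditions: Ac2O, DMAP, Et3N, CH2Cl2, 23 → 40 °C
Reagents that add atoms: acetic anhydride, CC(=O)OC(C)=O
Why: DMAP-catalysed acetylation of a tertiary α-ketol, as practised on tertiary α-hydroxy ketones of the steroid series; no other hydroxyl is present, so neither selectivity nor acyl migration is an issue at this stage.

Step 14
Reactants: 22 (4S,5R,10R)-4-acetoxyeudesm-7(11)-ene-3,8-dione
Product: 23 (3S,4S,5R,10R)-4-acetoxy-3-hydroxyeudesm-7(11)-en-8-one (3β-alcohol)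
Conditions: NaBH4, MeOH/CH2Cl2 (1:1), −78 °C; AcOH quench
Reagents that add atoms: none
Why: Borohydride in methanol–dichloromethane at low temperature reduces a saturated ketone, here further activated by the α-acetoxy group, faster than a conjugated tetrasubstituted enone. Hydride adds along the axial trajectory from the α-face, because equatorial approach is blocked by the axial 4β-methyl group, and gives the equatorial 3β-alcohol (C3 S); the cold, brief reaction and acidic quench limit acetyl migration.

Step 15
Reactants: 23 (3S,4S,5R,10R)-4-acetoxy-3-hydroxyeudesm-7(11)-en-8-one; 24 angelic acid [(Z)-2-methylbut-2-enoic acid]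
Product: 26 (3S,4S,5R,10R)-4-acetoxy-3-[(Z)-2-methylbut-2-enoyloxy]eudesm-7(11)-en-8-one (CNP0141494.1), via mixed anhydride 25 (not isolated)
Conditions: 24, 2,4,6-trichlorobenzoyl chloride, Et3N, toluene, 23 °C; then 23, toluene, 80 °C
Reagents that add atoms: 2,4,6-trichlorobenzoyl chloride, O=C(Cl)c1c(Cl)cc(Cl)cc1Cl (aroyl group of 25 only)
Why: Mixed-anhydride (Yamaguchi-type) esterification in which alcohol 23 attacks the less hindered angeloyl carbonyl of 25; leaving out a nucleophilic catalyst avoids conjugate addition–elimination at the acyl unit, so the Z geometry should be retained. No stereocentre is affected.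

## Compound list

1 | 3-methylcyclohex-2-en-1-one | CC1=CC(=O)CCC1 | starting material
2 | vinylmagnesium bromide | C=C[Mg]Br | starting material
3 | dimethyl(vinyl)aluminium | C=C[Al](C)C | intermediate (not isolated)
4 | dimethylaluminium (R)-3-methyl-3-vinylcyclohex-1-en-1-olate | C[Al](C)OC1=C[C@@](C)(C=C)CCC1 | intermediate (not isolated)
5 | (R)-trimethyl[(3-methyl-3-vinylcyclohex-1-en-1-yl)oxy]silane | C[Si](C)(C)OC1=C[C@@](C)(C=C)CCC1 | intermediate
6 | prenyl bromide (1-bromo-3-methylbut-2-ene) | CC(C)=CCBr | starting material
7 | lithium (R)-3-methyl-3-vinylcyclohex-1-en-1-olate | [Li+].[O-]C1=C[C@@](C)(C=C)CCC1 | intermediate (not isolated)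
8 | (2R,3R)-3-methyl-2-(3-methylbut-2-en-1-yl)-3-vinylcyclohexan-1-one (prenyl trans to vinyl) | O=C1CCC[C@](C)(C=C)[C@H]1CC=C(C)C | intermediate
9 | (2R,3S)-3-methyl-2-(3-methylbut-2-en-1-yl)-3-[2-(4,4,5,5-tetramethyl-1,3,2-dioxaborolan-2-yl)ethyl]cyclohexan-1-one | O=C1CCC[C@](C)(CCB2OC(C)(C)C(C)(C)O2)[C@H]1CC=C(C)C | intermediate (not isolated)
10 | (2R,3R)-3-(2-hydroxyethyl)-3-methyl-2-(3-methylbut-2-en-1-yl)cyclohexan-1-one | O=C1CCC[C@](C)(CCO)[C@H]1CC=C(C)C | intermediate
11 | (2R,3R)-3-methyl-2-(3-methylbut-2-en-1-yl)-3-(2-oxoethyl)cyclohexan-1-one | O=C1CCC[C@](C)(CC=O)[C@H]1CC=C(C)C | intermediate (key-step precursor)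
12 | (4aR,6S,7R,8aR)-6-hydroxy-4a-methyl-7-(prop-1-en-2-yl)octahydronaphthalen-1(2H)-one (trans-fused; 8α-OH, 7β-isopropenyl in eudesmane terms) | O=C1CCC[C@]2(C)C[C@H](O)[C@@H](C(C)=C)C[C@@H]12 | intermediate (key-step product)
13 | (4aR,6S,7R,8aR)-6-[(tert-butyldimethylsilyl)oxy]-4a-methyl-7-(prop-1-en-2-yl)octahydronaphthalen-1(2H)-one | O=C1CCC[C@]2(C)C[C@H](O[Si](C)(C)C(C)(C)C)[C@@H](C(C)=C)C[C@@H]12 | intermediate
14 | potassium enolate of 13 (C3=C4 enolate) | [K+].[O-]C1=CCC[C@]2(C)C[C@H](O[Si](C)(C)C(C)(C)C)[C@@H](C(C)=C)C[C@@H]12 | intermediate (not isolated)
15 | (4aR,6S,7R,8aR)-6-[(tert-butyldimethylsilyl)oxy]-4a-methyl-7-(prop-1-en-2-yl)-3,4,4a,5,6,7,8,8a-octahydronaphthalen-1-yl trifluoromethanesulfonate | FC(F)(F)S(=O)(=O)OC1=CCC[C@]2(C)C[C@H](O[Si](C)(C)C(C)(C)C)[C@@H](C(C)=C)C[C@@H]12 | intermediate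
16 | tert-butyldimethylsilyl ether of (5R,7R,8S,10R)-eudesma-3,11-dien-8-ol | CC1=CCC[C@]2(C)C[C@H](O[Si](C)(C)C(C)(C)C)[C@@H](C(C)=C)C[C@@H]12 | intermediate
17 | (5R,7R,8S,10R)-eudesma-3,11-dien-8-ol | CC1=CCC[C@]2(C)C[C@H](O)[C@@H](C(C)=C)C[C@@H]12 | intermediate
18 | (5R,7R,10R)-eudesma-3,11-dien-8-one | CC1=CCC[C@]2(C)CC(=O)[C@@H](C(C)=C)C[C@@H]12 | intermediate (not isolated)
19 | (5R,10R)-eudesma-3,7(11)-dien-8-one | CC1=CCC[C@]2(C)CC(=O)C(=C(C)C)C[C@@H]12 | intermediate
20 | (3R,4S,5R,10R)-3,4-dihydroxyeudesm-7(11)-en-8-one (3α,4α-diol) | O[C@@H]1CC[C@]2(C)CC(=O)C(=C(C)C)C[C@H]2[C@]1(C)O | intermediate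
21 | (4S,5R,10R)-4-hydroxyeudesm-7(11)-ene-3,8-dione (4α-hydroxyl) | O=C1CC[C@]2(C)CC(=O)C(=C(C)C)C[C@H]2[C@]1(C)O | intermediate
22 | (4S,5R,10R)-4-acetoxyeudesm-7(11)-ene-3,8-dione | O=C1CC[C@]2(C)CC(=O)C(=C(C)C)C[C@H]2[C@]1(C)OC(C)=O | intermediate
23 | (3S,4S,5R,10R)-4-acetoxy-3-hydroxyeudesm-7(11)-en-8-one (3β-alcohol) | O[C@H]1CC[C@]2(C)CC(=O)C(=C(C)C)C[C@H]2[C@]1(C)OC(C)=O | intermediate
24 | angelic acid, (Z)-2-methylbut-2-enoic acid | C/C=C(/C)C(=O)O | starting material
25 | (Z)-2-methylbut-2-enoic 2,4,6-trichlorobenzoic anhydride | C/C=C(/C)C(=O)OC(=O)c1c(Cl)cc(Cl)cc1Cl | intermediate (not isolated)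
26 | (3S,4S,5R,10R)-4-acetoxy-3-[(Z)-2-methylbut-2-enoyloxy]eudesm-7(11)-en-8-one | C/C=C(/C)C(=O)O[C@H]1CC[C@]2(C)CC(=O)C(=C(C)C)C[C@H]2[C@]1(C)OC(C)=O | target

## Step count and least certain steps

Total step count: 15. Longest linear sequence: 15 steps (the route is linear from 1).

**Step 5 (key step).**
- What may go wrong: competition at the Lewis acid. The ring ketone can sequester Me2AlCl and, once complexed, enolise toward C3, so that aldol closure onto the aldehyde or chloride capture at C11 overtakes hydrogen transfer.
- A second concern is incomplete convergence at the ring fusion. If the C2 epimer of 11 cyclises through a chair that places the new C8 oxygen syn to the angular methyl group, that material resists epimerisation and has to be removed by chromatography.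
- Fallback: run the closure with the ketone masked. Setting out from 8, ketalisation with 1,2-bis(trimethylsilyloxy)ethane and catalytic TMSOTf (CH2Cl2, −78 °C) gives the ethylene ketal F6. Hydroboration–oxidation with 9-BBN, now free of any carbonyl, gives ketal alcohol F7, and Dess–Martin oxidation gives ketal aldehyde F8. The Me2AlCl ene closure then gives the ketal of the ring-closed alcohol F9. Aqueous HCl in THF removes the ketal and K2CO3 in methanol equilibrates C5, which returns the route at 12.

**Step 1.**
- What may go wrong: loss of enantioselectivity, or methyl transfer in competition with vinyl transfer. The mixed alane is made from a Grignard reagent, and the magnesium salts may open an unselective background pathway.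
- Fallback: exchange the roles of nucleophile and acceptor. Setting out from 2, addition to 3-ethoxycyclohex-2-en-1-one and acidic hydrolysis give 3-vinylcyclohex-2-en-1-one F1. MeMgBr with Cu(OTf)2 and a chiral imidazolium-derived carbene ligand adds to F1 in the 1,4-sense, not the 1,6-sense, to give the bromomagnesium enolate F2. TMSCl with Et3N converts F2 into 5, where the route resumes.

**Step 2.**
- What may go wrong: proton transfer between the product ketone and unreacted enolate, which leads to regioisomeric and multiple alkylation at this hindered position.
- Fallback: make the C–C bond within an ion pair. Setting out from 5, enolate 7 is generated as before and acylated on oxygen with prenyl chloroformate to give the enol carbonate F3. Pd(PPh3)4 (zerovalent palladium) in THF then effects decarboxylative allylation at the less substituted allyl terminus and returns the route at 8.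
- This fallback does not change the facial outcome at C2, which is dealt with in step 5.

**Step 3.**
- What may go wrong: reduction of the ketone in competition with a slow hydroboration of the vinyl group, which sits on a quaternary carbon.
- Fallback: give up chemoselectivity and correct the oxidation level afterwards. Setting out from 8, LiAlH4 reduction gives the cyclohexanol F4 (both carbinol epimers). Treatment with 9-BBN and then NaOH/H2O2 gives the diol F5. A double Swern oxidation (oxalyl chloride, DMSO, Et3N) converts both carbinols and returns the route at 11, bypassing 10.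

**Step 14 (with step 15).**
- What may go wrong: over-reduction at the C8 enone, and migration of the acetyl group from the tertiary O4 to the new secondary O3, during the reduction or during the warm esterification.
- Fallback: postpone the acetate. Setting out from 21, hydroxyl-directed reduction with Me4NBH(OAc)3 (MeCN/AcOH, −20 °C) delivers hydride from the face of the 4α-hydroxyl and gives the trans-diol F10; this reagent leaves ketones without a neighbouring hydroxyl alone. The mixed-anhydride angeloylation of step 15 then acylates only the secondary alcohol and gives the hydroxy angelate F11. Ac2O with catalytic Sc(OTf)3 (MeCN, −20 °C) acetylates the tertiary alcohol and returns the route at 26.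

## Further compounds

F1 | step 1 | 3-vinylcyclohex-2-en-1-one | C=CC1=CC(=O)CCC1
F2 | step 1 | bromomagnesium (R)-3-methyl-3-vinylcyclohex-1-en-1-olate | Br[Mg]OC1=C[C@@](C)(C=C)CCC1
F3 | step 2 | (R)-3-methyl-3-vinylcyclohex-1-en-1-yl 3-methylbut-2-en-1-yl carbonate | CC(C)=CCOC(=O)OC1=C[C@@](C)(C=C)CCC1
F4 | step 3 | (2R,3R)-3-methyl-2-(3-methylbut-2-en-1-yl)-3-vinylcyclohexan-1-ol (both C1 epimers) | OC1CCC[C@](C)(C=C)[C@H]1CC=C(C)C
F5 | step 3 | (2R,3R)-3-(2-hydroxyethyl)-3-methyl-2-(3-methylbut-2-en-1-yl)cyclohexan-1-ol (both C1 epimers) | OC1CCC[C@](C)(CCO)[C@H]1CC=C(C)C
F6 | step 5 | (6R,7R)-7-methyl-6-(3-methylbut-2-en-1-yl)-7-vinyl-1,4-dioxaspiro[4.5]decane (ethylene ketal of 8) | C12(OCCO1)CCC[C@](C)(C=C)[C@H]2CC=C(C)C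
F7 | step 5 | ethylene ketal of 10 | C12(OCCO1)CCC[C@](C)(CCO)[C@H]2CC=C(C)C
F8 | step 5 | ethylene ketal of 11 | C12(OCCO1)CCC[C@](C)(CC=O)[C@H]2CC=C(C)C
F9 | step 5 | ethylene ketal of 12 | C13(OCCO1)CCC[C@]2(C)C[C@H](O)[C@@H](C(C)=C)C[C@@H]32
F10 | step 14 | (3S,4S,5R,10R)-3,4-dihydroxyeudesm-7(11)-en-8-one (3β,4α-diol) | O[C@H]1CC[C@]2(C)CC(=O)C(=C(C)C)C[C@H]2[C@]1(C)O
F11 | step 14 | (3S,4S,5R,10R)-4-hydroxy-3-[(Z)-2-methylbut-2-enoyloxy]eudesm-7(11)-en-8-one | C/C=C(/C)C(=O)O[C@H]1CC[C@]2(C)CC(=O)C(=C(C)C)C[C@H]2[C@]1(C)O
A1 | alternative 1 | (3S)-3-[(tert-butyldimethylsilyl)oxy]germacrone (germacrane numbering; 1(10)E,4E) | C/C/1=C\CC(=C(C)C)C(=O)C/C(=C/C[C@@H]1O[Si](C)(C)C(C)(C)C)/C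
A2 | alternative 1 | 3β-[(tert-butyldimethylsilyl)oxy]-4α-hydroxyeudesm-7(11)-en-8-one | CC(C)(C)[Si](C)(C)O[C@H]1CC[C@]2(C)CC(=O)C(=C(C)C)C[C@H]2[C@]1(C)O
A3 | alternative 2 | 2-[2-(3-hydroxy-2,6-dimethylphenyl)ethyl]prop-2-en-1-yl methyl carbonate | COC(=O)OCC(=C)CCc1c(C)ccc(O)c1C
A4 | alternative 2 | (4aS)-1,4a-dimethyl-6-methylidene-5,6,7,8-tetrahydronaphthalen-2(4aH)-one (10β-methyl in eudesmane terms) | CC1=C2CCC(=C)C[C@@]2(C)C=CC1=O
A5 | alternative 3 | tert-butyldimethyl{[(5E)-6-methyl-3-(propan-2-ylidene)undeca-1,5-dien-9-yn-2-yl]oxy}silane | CC#CCC/C(C)=C/CC(=C(C)C)C(=C)O[Si](C)(C)C(C)(C)C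
A6 | alternative 3 | (5R,10R)-eudesma-3,7(11)-dien-8-one (identical with 19) | CC1=CCC[C@]2(C)CC(=O)C(=C(C)C)C[C@@H]12
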